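**Plan**
- Retrosynthesis: O1–C2 of the dihydrofuran ring is cut first, giving a phenol and a benzylic carbinol whose oxygen is traded for boron. C2–C1' and C3–C3a are then cut together, leaving a trimethoxyphenylboron unit, a (Z)-propenyl unit and a bromophenol.
- Enabling feature: C2 and C3 are neighbouring CH carbons of the dihydrofuran ring. C2 carries C1' of the trimethoxyphenyl ring and O1; C3 carries C3a of the benzo ring and the methyl group. Both aryl carbons can therefore be added across a propenyl C=C whose boron marks the future O1–C2 bond.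
- Forward: the boron ester and the aryl bromide are each made in two steps, the chain is joined in one three-component coupling, and the only new ring, the dihydrofuran, closes last.
- Stereochemistry: C3 comes from the chiral ligand on palladium (choice of alkene face) and C2 from anti addition across the Z alkene. Oxidation of C–B retains C2 and the Mitsunobu closure inverts it, giving the trans (2R,3R) compound.

Key step: step 5

Assumption: the (Rp,Rp) hand of the ferrocenyl bisphosphine is taken to steer palladium to the alkene face that leads to the (1S,2S) boronate 13; should the sense prove opposite, the commercially available mirror-image ligand is used with nothing else changed.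

Step 1
Reactants: 1 acenaphthylene-1,2-dione (acenaphthoquinone)
Product: 2 cis-(1R,2S)-1,2-dimethyl-1,2-dihydroacenaphthylene-1,2-diol (meso "mac" diol)
Conditions: AlMe3 (3 equiv, hexanes), toluene, 0 °C to rt; aq. potassium sodium tartrate; recrystallisation
Reagents that add atoms: trimethylaluminium, C[Al](C)C
Why: Twofold 1,2-addition of methyl to the 1,2-diketone (carbonyl alkylation by an organoaluminium reagent), the second methyl entering anti to the bulky aluminium alkoxide so that the cis diol should predominate, and any trans diol is purged in step 2 because it cannot bridge boron.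

Step 2
Reactants: 3 (3,4,5-trimethoxyphenyl)boronic acid; 2 cis-1,2-dimethyl-1,2-dihydroacenaphthylene-1,2-diol
Product: 4 3,4,5-trimethoxyphenylboronic acid mac ester (cyclic boronate of diol 2, ArB(mac))
Conditions: toluene, reflux, Dean–Stark trap
Reagents that add atoms: none
Why: Boronic ester formation by condensation of a boronic acid with a cis-1,2-diol, driven by azeotropic removal of water; this rigid, hindered diol is the boron ligand that disfavours direct boron-to-palladium transfer in step 5.

Step 3
Reactants: 5 5-bromovanillin (3-bromo-4-hydroxy-5-methoxybenzaldehyde)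
Product: 6 3-bromo-4-(tert-butyldimethylsilyloxy)-5-methoxybenzaldehyde
Conditions: TBSCl, imidazole, DMF, rt
Reagents that add atoms: tert-butyldimethylsilyl chloride, CC(C)(C)[Si](C)(C)Cl
Why: Imidazole-promoted silylation of the only acidic hydroxyl (silyl ether formation) masks the phenol for the organometallic steps with a group that fluoride later removes without touching the propenyl group.

Step 4
Reactants: 6 3-bromo-4-(tert-butyldimethylsilyloxy)-5-methoxybenzaldehyde; 7 5-(ethylsulfonyl)-1-phenyl-1H-tetrazole
Product: 9 (E)-[2-bromo-6-methoxy-4-(prop-1-enyl)phenoxy](tert-butyl)dimethylsilane, via potassiated ethyl sulfone 8 (not isolated)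
Conditions: 7, KN(SiMe3)2, DME, −60 °C; then 6, −60 °C to rt
Reagents that add atoms: none
Why: Julia–Kocienski olefination, in which the metallated phenyltetrazolyl sulfone adds to the aldehyde and Smiles rearrangement with loss of SO2 and the tetrazololate gives the alkene, the potassium counter-ion in DME favouring the anti adduct and hence the E-propenyl group.

Step 5
Reactants: 10 (Z)-1-bromoprop-1-ene; 4 3,4,5-trimethoxyphenylboronic acid mac ester; 9 (E)-[2-bromo-6-methoxy-4-(prop-1-enyl)phenoxy](tert-butyl)dimethylsilane
Product: 13 mac boronic ester of (1S,2S)-2-[2-(tert-butyldimethylsilyloxy)-3-methoxy-5-((E)-prop-1-enyl)phenyl]-1-(3,4,5-trimethoxyphenyl)propylboron, via (Z)-prop-1-enyllithium 11 (not isolated), via lithium boron ate complex 12 (not isolated)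
Conditions: 10 (1.1 equiv), t-BuLi (2.0 equiv), Et2O, −78 °C; 4, −78 °C to rt; solvent exchange to THF; 9, Pd(OAc)2 (3 mol %), (Rp,Rp)-1,1'-bis[bis(4-methoxy-3,5-dimethylphenyl)phosphino]-2,2'-bis[(S)-α-(dimethylamino)benzyl]ferrocene (3.6 mol %), KOSO2CF3 (KOTf, 2 equiv), THF, 60 °C
Reagents that add atoms: none
Why: Bromine–lithium exchange on 10 proceeds with retention of the Z geometry, and 11 adds to the boron of 4 to give ate complex 12. Oxidative addition of 9 to zerovalent palladium, with KOTf taking up bromide, gives a cationic arylpalladium that binds the propenyl π bond of 12; the trimethoxyphenyl group then shifts from boron to the boron-bearing carbon anti to palladium (1,2-metallate shift), and C–C reductive elimination with retention joins the silyloxyaryl ring to the methyl-bearing carbon. The closest known reaction type is the palladium-catalysed enantioselective conjunctive cross-coupling of β-substituted alkenylboron ate complexes of the mac diol with aryl electrophiles. No ring closes in this step. The methyl-bearing carbon (future C3) is set by the chiral ferrocenyl bisphosphine, which selects the alkene face bound by palladium, and the boron-bearing carbon (future C2) follows from the stereospecific anti addition across the geometrically pure Z alkene, giving the like (1S,2S) diastereomer. The step needs the metallate shift to outrun direct transfer of the propenyl group to palladium and β-hydride elimination, which the hindered mac diol, the readily migrating electron-rich aryl group and the wide-bite-angle ligand secure, while the E-propenyl side chain of 9 is an unactivated internal alkene that does not compete for palladium.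

Step 6
Reactants: 13 (1S,2S)-1,2-diarylpropyl mac boronate
Product: 14 (1S,2R)-2-[2-(tert-butyldimethylsilyloxy)-3-methoxy-5-((E)-prop-1-enyl)phenyl]-1-(3,4,5-trimethoxyphenyl)propan-1-ol
Conditions: H2O2 (30 % aq.), NaOH (3 M aq.), THF, 0 °C to rt; Na2S2O3 quench
Reagents that add atoms: hydrogen peroxide, OO
Why: Oxidation of a boronic ester, in which hydroperoxide adds to boron and the benzylic carbon migrates from boron to oxygen with retention, so the carbinol keeps the spatial arrangement of the C–B bond, while the electron-rich propenyl group is inert to nucleophilic peroxide and any early loss of the silyl group would only anticipate step 7.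

Step 7
Reactants: 14 silyl-protected (1S,2R) carbinol
Product: 15 (1S,2R)-2-[2-hydroxy-3-methoxy-5-((E)-prop-1-enyl)phenyl]-1-(3,4,5-trimethoxyphenyl)propan-1-ol
Conditions: TBAF (1.1 equiv), THF, 0 °C; aq. NH4Cl
Reagents that add atoms: none
Why: Fluoride-mediated desilylation of the aryl silyl ether frees the phenol under conditions that leave the benzylic alcohol, the propenyl group and both stereocentres untouched.

Step 8
Reactants: 15 (1S,2R) phenol carbinol
Product: 16 (2R,3R)-7-methoxy-3-methyl-5-[(E)-prop-1-enyl]-2-(3,4,5-trimethoxyphenyl)-2,3-dihydro-1-benzofuran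
Conditions: PPh3, DIAD, THF, 0 °C to rt
Reagents that add atoms: none
Why: Intramolecular Mitsunobu etherification, in which the phenol protonates the betaine, the secondary benzylic alcohol is activated as its oxyphosphonium ion and the phenoxide displaces it by 5-exo-tet SN2 with inversion, turning the (1S) carbinol carbon into (2R) and placing aryl and methyl trans, the twisted 4-methoxy group of the trimethoxyphenyl ring limiting ionisation.

**Compound list**
1 | acenaphthylene-1,2-dione | O=C1C(=O)c2cccc3cccc1c23 | starting material
2 | cis-(1R,2S)-1,2-dimethyl-1,2-dihydroacenaphthylene-1,2-diol (mac diol) | C[C@]1(O)c2cccc3cccc(c23)[C@@]1(C)O | intermediate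
3 | (3,4,5-trimethoxyphenyl)boronic acid | COc1cc(B(O)O)cc(OC)c1OC | starting material
4 | 3,4,5-trimethoxyphenylboronic acid mac ester | COc1cc(B2O[C@@]3(C)c4cccc5cccc(c45)[C@@]3(C)O2)cc(OC)c1OC | intermediate
5 | 5-bromovanillin | O=Cc1cc(Br)c(O)c(OC)c1 | starting material
6 | 3-bromo-4-(tert-butyldimethylsilyloxy)-5-methoxybenzaldehyde | O=Cc1cc(Br)c(O[Si](C)(C)C(C)(C)C)c(OC)c1 | intermediate
7 | 5-(ethylsulfonyl)-1-phenyl-1H-tetrazole | CCS(=O)(=O)c1nnnn1-c1ccccc1 | starting material
8 | potassium 1-[(1-phenyl-1H-tetrazol-5-yl)sulfonyl]ethan-1-ide | [K+].C[CH-]S(=O)(=O)c1nnnn1-c1ccccc1 | intermediate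
9 | (E)-[2-bromo-6-methoxy-4-(prop-1-enyl)phenoxy](tert-butyl)dimethylsilane | C/C=C/c1cc(OC)c(O[Si](C)(C)C(C)(C)C)c(Br)c1 | intermediate
10 | (Z)-1-bromoprop-1-ene | C/C=C\Br | starting material
11 | (Z)-prop-1-enyllithium | C/C=C\[Li] | intermediate
12 | lithium (Z)-prop-1-enyl(3,4,5-trimethoxyphenyl)borate of the mac diol (configuration at boron immaterial) | [Li+].C/C=C\[B-]1(c2cc(OC)c(OC)c(OC)c2)O[C@@]2(C)c3cccc4cccc(c34)[C@@]2(C)O1 | intermediate
13 | mac boronic ester of (1S,2S)-2-[2-(tert-butyldimethylsilyloxy)-3-methoxy-5-((E)-prop-1-enyl)phenyl]-1-(3,4,5-trimethoxyphenyl)propylboron | C/C=C/c1cc(OC)c(O[Si](C)(C)C(C)(C)C)c(c1)[C@@H](C)[C@@H](c1cc(OC)c(OC)c(OC)c1)B1O[C@@]2(C)c3cccc4cccc(c34)[C@@]2(C)O1 | intermediate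
14 | (1S,2R)-2-[2-(tert-butyldimethylsilyloxy)-3-methoxy-5-((E)-prop-1-enyl)phenyl]-1-(3,4,5-trimethoxyphenyl)propan-1-ol | C/C=C/c1cc(OC)c(O[Si](C)(C)C(C)(C)C)c(c1)[C@@H](C)[C@@H](c1cc(OC)c(OC)c(OC)c1)O | intermediate
15 | (1S,2R)-2-[2-hydroxy-3-methoxy-5-((E)-prop-1-enyl)phenyl]-1-(3,4,5-trimethoxyphenyl)propan-1-ol | C/C=C/c1cc(OC)c(O)c(c1)[C@@H](C)[C@@H](c1cc(OC)c(OC)c(OC)c1)O | intermediate
16 | (2R,3R)-7-methoxy-3-methyl-5-[(E)-prop-1-enyl]-2-(3,4,5-trimethoxyphenyl)-2,3-dihydro-1-benzofuran | C/C=C/c1cc(OC)c2c(c1)[C@@H](C)[C@H](c1cc(OC)c(OC)c(OC)c1)O2 | target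

**Totals**
Total step count: 8. Longest linear sequence: 6 steps (steps 3, 4, 5, 6, 7, 8 from 5-bromovanillin; equally steps 1, 2, 5, 6, 7, 8 from acenaphthoquinone).

**Steps most likely to fail**

Step 5. With the less documented Z geometry, direct transfer of the propenyl group from boron to palladium (simple cross-coupling) may outpace the metallate shift. Binding of the alkene next to the ortho silyloxy group may be slow or poorly face-selective, and bromide may inhibit the cationic palladium. The fallback uses the better documented E geometry and corrects C2 afterwards, setting out from 4 and 9. (E)-1-Bromoprop-1-ene and t-BuLi in Et2O at −78 °C give (E)-prop-1-enyllithium F1, which adds to 4 to give the E-configured lithium ate complex F2. Conjunctive coupling of F2 with 9 under the catalyst of step 5 (ligand hand chosen so that the methyl-bearing carbon is as in 13) should give the (1R,2S) mac boronate F3, epimeric with 13 at the boron-bearing carbon. H2O2 and NaOH convert it with retention into the (1R,2R) silyl-protected carbinol F4. Intermolecular Mitsunobu esterification with 4-nitrobenzoic acid (PPh3, DIAD, THF) inverts the carbinol carbon and gives the (1S,2R) 4-nitrobenzoate F5. K2CO3 in MeOH removes both the ester and the aryl silyl ether, and the sequence comes back to the route at 15.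

Step 8. The activated benzylic oxyphosphonium ion may ionise, leading to elimination toward the styrene-type alkene or to incomplete inversion at C2. The fallback separates activation from ring closure and sets out from 14, with the phenol still silylated. (MeSO2)2O and Et3N in CH2Cl2 at −20 °C convert the carbinol with retention into the (1S,2R) methanesulfonate F6, used without purification. TBAF in THF at −20 °C to rt then unveils the phenoxide, which displaces the sulfonate intramolecularly with inversion (Williamson-type 5-exo-tet closure), and the sequence comes back to the route at 16.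

Step 4. The olefination may give incomplete E selectivity, and the base may strip the silyl group from the electron-poor aryl silyl ether. The fallback gives up kinetic E control for a thermodynamic correction and sets out from 6. Ethyltriphenylphosphonium bromide and KOt-Bu in THF at 0 °C give ethylidenetriphenylphosphorane F7, whose Wittig reaction with 6 should give the propenyl arene mainly as the Z isomer (Z)-[2-bromo-6-methoxy-4-(prop-1-enyl)phenoxy](tert-butyl)dimethylsilane F8. Catalytic PdCl2(MeCN)2 in CH2Cl2 at rt equilibrates the β-methylstyrene to the more stable E isomer without touching the aryl bromide, and the sequence comes back to the route at 9.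

**Further compounds**
F1 | step 5 | (E)-prop-1-enyllithium | C/C=C/[Li]
F2 | step 5 | lithium (E)-prop-1-enyl(3,4,5-trimethoxyphenyl)borate of the mac diol | [Li+].C/C=C/[B-]1(c2cc(OC)c(OC)c(OC)c2)O[C@@]2(C)c3cccc4cccc(c34)[C@@]2(C)O1
F3 | step 5 | mac boronic ester of (1R,2S)-2-[2-(tert-butyldimethylsilyloxy)-3-methoxy-5-((E)-prop-1-enyl)phenyl]-1-(3,4,5-trimethoxyphenyl)propylboron | C/C=C/c1cc(OC)c(O[Si](C)(C)C(C)(C)C)c(c1)[C@@H](C)[C@H](c1cc(OC)c(OC)c(OC)c1)B1O[C@@]2(C)c3cccc4cccc(c34)[C@@]2(C)O1
F4 | step 5 | (1R,2R)-2-[2-(tert-butyldimethylsilyloxy)-3-methoxy-5-((E)-prop-1-enyl)phenyl]-1-(3,4,5-trimethoxyphenyl)propan-1-ol | C/C=C/c1cc(OC)c(O[Si](C)(C)C(C)(C)C)c(c1)[C@@H](C)[C@H](c1cc(OC)c(OC)c(OC)c1)O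
F5 | step 5 | (1S,2R)-2-[2-(tert-butyldimethylsilyloxy)-3-methoxy-5-((E)-prop-1-enyl)phenyl]-1-(3,4,5-trimethoxyphenyl)propyl 4-nitrobenzoate | C/C=C/c1cc(OC)c(O[Si](C)(C)C(C)(C)C)c(c1)[C@@H](C)[C@@H](c1cc(OC)c(OC)c(OC)c1)OC(=O)c1ccc(cc1)[N+](=O)[O-]
F6 | step 8 | (1S,2R)-2-[2-(tert-butyldimethylsilyloxy)-3-methoxy-5-((E)-prop-1-enyl)phenyl]-1-(3,4,5-trimethoxyphenyl)propyl methanesulfonate | C/C=C/c1cc(OC)c(O[Si](C)(C)C(C)(C)C)c(c1)[C@@H](C)[C@@H](c1cc(OC)c(OC)c(OC)c1)OS(C)(=O)=O
F7 | step 4 | ethylidenetriphenylphosphorane | CC=P(c1ccccc1)(c1ccccc1)c1ccccc1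
F8 | step 4 | (Z)-[2-bromo-6-methoxy-4-(prop-1-enyl)phenoxy](tert-butyl)dimethylsilane | C/C=C\c1cc(OC)c(O[Si](C)(C)C(C)(C)C)c(Br)c1
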